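**Retrosynthetic overview**
- The target comes from its N1,N4-methylene (hexahydropyrimidine) derivative. The CH2 bridge masks the central spermidine nitrogen and is removed last.
- The dihydrofuran ring comes from a 5-exo oxa-Michael closure of a phenol onto an (S)-4,4-disubstituted cyclohexenone. That enone comes from an enantioselective CuH desymmetrisation of a prochiral macrocyclic cyclohexa-2,5-dienone.
- Both Z-acrylamides come from syn semi-hydrogenation of the corresponding macrocyclic diyne.
- The 20-membered ring, the quaternary carbon and the dienone come from one macrocyclising para–ortho oxidative phenol coupling of an acyclic bis(arylpropioloyl)spermidine, the didehydro analogue of dicoumaroylspermidine.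
- The acyclic precursor comes from spermidine, CH2O, 4-iodophenol and propiolic acid. Ring order: temporary hexahydropyrimidine, then macrocycle with dienone, then dihydrofuran.

Assumption: the Z,Z geometry and the (4aR,9bS) configuration in the SMILES are taken literally; (S,S)-Ph-BPE is written in step 8, and its commercially available antipode is used if the first run shows the opposite sense of induction.

Spermidine numbering: N1 is the propyl-end N, N4 the central N, N8 the butyl-end N.

**Step 1**
Reactants: 1 4-iodophenol; 2 propiolic acid
Product: 3 3-(4-hydroxyphenyl)prop-2-ynoic acid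
Conditions: Pd(PPh3)4 (2.5 mol %), DBU (3.5 equiv), DMSO, 30 °C; cold 1 M HCl work-up
Reagents that add atoms: none
Why: Copper-free Sonogashira coupling of an aryl iodide with propiolic acid stops at the arylpropiolic acid below about 40 °C without decarboxylation, and the phenoxide does not interfere.

**Step 2**
Reactants: 3 3-(4-hydroxyphenyl)prop-2-ynoic acid
Product: 5 3-[4-(triisopropylsilyloxy)phenyl]prop-2-ynoic acid, via bis-TIPS silyl ester 4 (not isolated)
Conditions: TIPSCl (2.3 equiv), imidazole, DMF, rt; then K2CO3, THF/MeOH/H2O, rt; 1 M HCl to pH 3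
Reagents that add atoms: triisopropylsilyl chloride, CC(C)[Si](Cl)(C(C)C)C(C)C
Why: Exhaustive silylation followed by selective hydrolysis of the much more labile silyl ester (silyl ether protection) masks only the phenol, and TIPS is chosen because it resists phenol-to-phenol silyl transfer, acid and I(III).

**Step 3**
Reactants: 6 spermidine
Product: 7 4-(hexahydropyrimidin-1-yl)butan-1-amine (N1,N4-methylenespermidine)
Conditions: 37 % aq. CH2O (1.0 equiv), H2O, 0 °C → rt
Reagents that add atoms: formaldehyde, C=O
Why: In this aminal formation one equivalent of formaldehyde condenses selectively with the 1,3-diamine half to the six-membered ring, which masks N4 and leaves N8 as the only primary amine.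

**Step 4**
Reactants: 3 3-(4-hydroxyphenyl)prop-2-ynoic acid; 7 4-(hexahydropyrimidin-1-yl)butan-1-amine
Product: 9 N-[4-(hexahydropyrimidin-1-yl)butyl]-3-(4-hydroxyphenyl)prop-2-ynamide, via NHS ester 8 (not isolated)
Conditions: DIC, N-hydroxysuccinimide, THF, 0 °C; then added slowly to 7 (1.1 equiv), THF/DMF, −20 → 0 °C
Reagents that add atoms: none
Why: In this active-ester amidation the unhindered primary amine out-competes the less basic, more hindered aminal NH for the NHS ester at low temperature, and the neutral phenol is not acylated.

**Step 5**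
Reactants: 9 N-[4-(hexahydropyrimidin-1-yl)butyl]-3-(4-hydroxyphenyl)prop-2-ynamide; 5 3-[4-(triisopropylsilyloxy)phenyl]prop-2-ynoic acid
Product: 11 N8-[3-(4-hydroxyphenyl)propioloyl]-N1-{3-[4-(triisopropylsilyloxy)phenyl]propioloyl}-N1,N4-methylenespermidine (acyclic precursor), via OAt ester 10 (not isolated)
Conditions: DIC, HOAt, CH2Cl2/DMF, 0 °C → rt
Reagents that add atoms: none
Why: Carbodiimide/HOAt amidation acylates the only remaining N–H amine (ring N1) faster than the neutral phenol, which places the free phenol on the butyl end and the masked phenol on the propyl end, as the target's orientation requires.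

**Step 6**
Reactants: 11 acyclic bis(arylpropiolamide)
Product: 12 macrocyclic diyne cyclohexa-2,5-dienone (achiral; dienone C4 carries the N8-ynamide arm and the aryl carbon ortho to OTIPS of the N1-arylpropiolamide ring)
Conditions: TFA (2 equiv), PIFA (1.05 equiv), HFIP, 0 °C, separate syringe-pump addition of 11 and PIFA over 8 h to 1 mM; NaHCO3 quench
Reagents that add atoms: none
Why: Proposed new method: only the free phenol exchanges onto I(III); the HFIP-stabilised phenoxenium (or its iodane) is attacked at its para carbon by the position ortho to OTIPS of the tethered aryl silyl ether, and loss of H+ gives the 4-aryl-4-alkynyl dienone and closes the macrocycle in one event; N4 is shielded as its ammonium trifluoroacetate; the alkynes shut down side-chain (C8, lignan-type) coupling and ipso attack by the amide because they are linear and cannot carry the charge next to the carbonyl; the closest known reaction types are the PIFA/fluoroalcohol intramolecular para–ortho phenol–aryl ether coupling to cyclohexadienones (Kita-type oxidative dearomatisation) and Pummerer-ketone formation.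

**Step 7**
Reactants: 12 macrocyclic diyne dienone
Product: 13 macrocyclic (Z,Z)-bis(acrylamide) cyclohexa-2,5-dienone (achiral)
Conditions: H2 (1 atm), Lindlar catalyst, quinoline, EtOAc/MeOH, rt, stopped at 2.0 equiv uptake
Reagents that add atoms: none
Why: Lindlar semi-hydrogenation delivers H2 syn to both ynamides and sets both Z-alkenes, because the alkynes displace the hindered dienone C=C bonds from the poisoned Pd surface.

**Step 8**
Reactants: 13 macrocyclic (Z,Z)-dienone
Product: 16 (4aR,9bS)-N1,N4-methylene derivative of the target (cis-fused hexahydrodibenzofuran-3-one), via silyl dienol ether 14 (not isolated), via enone phenol 15 (not isolated)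
Conditions: Cu(OAc)2 (5 mol %), (S,S)-Ph-BPE (5.5 mol %), MeSiH(OMe)2 (1.3 equiv), toluene, −20 °C; then TBAF/AcOH (1:1, 2.5 equiv), THF, 0 °C → rt
Reagents that add atoms: none
Why: In this desymmetrising asymmetric CuH 1,4-reduction the chiral bisphospholane–CuH distinguishes the two enantiotopic enone arms and fixes the quaternary centre as S (14 being parked as a silyl dienol ether against over-reduction), and fluoride then frees 15, whose 5-exo-trig oxa-Michael addition can reach the enone β-carbon only from the face carrying the aryl ring, giving the cis-fused 4aR centre.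

**Step 9**
Reactants: 16 (4aR,9bS)-N1,N4-methylene derivative
Product: 17 target, (4aR,9bS)-(Z,Z)-macrocyclic spermidine bis-lactam bridging C9b and C8 of 1,2,4,4a-tetrahydrodibenzofuran-3-one
Conditions: malonic acid (3 equiv), pyridine, EtOH, reflux, 2 h
Reagents that add atoms: none
Why: In this Knoevenagel–Doebner scavenging the N-acyl aminal opens reversibly to the iminium and malonic acid removes the CH2 unit irreversibly, while the amine stays protonated, the quaternary centre cannot epimerise and C4a can only re-close cis.

**Compound list**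
1 | 4-iodophenol | Oc1ccc(I)cc1 | starting material
2 | propiolic acid | C#CC(=O)O | starting material
3 | 3-(4-hydroxyphenyl)prop-2-ynoic acid | OC(=O)C#Cc1ccc(O)cc1 | intermediate
4 | triisopropylsilyl 3-[4-(triisopropylsilyloxy)phenyl]prop-2-ynoate | CC(C)[Si](C(C)C)(C(C)C)OC(=O)C#Cc1ccc(O[Si](C(C)C)(C(C)C)C(C)C)cc1 | intermediate
5 | 3-[4-(triisopropylsilyloxy)phenyl]prop-2-ynoic acid | OC(=O)C#Cc1ccc(O[Si](C(C)C)(C(C)C)C(C)C)cc1 | intermediate
6 | spermidine | NCCCCNCCCN | starting material
7 | 4-(hexahydropyrimidin-1-yl)butan-1-amine | NCCCCN1CCCNC1 | intermediate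
8 | N-succinimidyl 3-(4-hydroxyphenyl)prop-2-ynoate | O=C(C#Cc1ccc(O)cc1)ON1C(=O)CCC1=O | intermediate
9 | N-[4-(hexahydropyrimidin-1-yl)butyl]-3-(4-hydroxyphenyl)prop-2-ynamide | Oc1ccc(cc1)C#CC(=O)NCCCCN2CCCNC2 | intermediate
10 | 7-azabenzotriazol-1-yl 3-[4-(triisopropylsilyloxy)phenyl]prop-2-ynoate | O=C(C#Cc1ccc(O[Si](C(C)C)(C(C)C)C(C)C)cc1)On1nnc2cccnc12 | intermediate
11 | acyclic bis(arylpropiolamide) of N1,N4-methylenespermidine | Oc1ccc(cc1)C#CC(=O)NCCCCN2CCCN(C2)C(=O)C#Cc3ccc(O[Si](C(C)C)(C(C)C)C(C)C)cc3 | intermediate
12 | macrocyclic diyne cyclohexa-2,5-dienone | O=C1C=CC2(C=C1)C#CC(=O)NCCCCN3CCCN(C3)C(=O)C#Cc4ccc(O[Si](C(C)C)(C(C)C)C(C)C)c2c4 | intermediate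
13 | macrocyclic (Z,Z)-bis(acrylamide) cyclohexa-2,5-dienone | O=C1C=CC2(C=C1)/C=C\C(=O)NCCCCN3CCCN(C3)C(=O)/C=C\c4ccc(O[Si](C(C)C)(C(C)C)C(C)C)c2c4 | intermediate
14 | (S)-dimethoxy(methyl)silyl dienol ether | CO[Si](C)(OC)OC1=CC[C@]2(C=C1)/C=C\C(=O)NCCCCN3CCCN(C3)C(=O)/C=C\c4ccc(O[Si](C(C)C)(C(C)C)C(C)C)c2c4 | intermediate
15 | (S)-4-(2-hydroxyaryl)-4-alkenylcyclohex-2-enone macrocycle | O=C1CC[C@]2(C=C1)/C=C\C(=O)NCCCCN3CCCN(C3)C(=O)/C=C\c4ccc(O)c2c4 | intermediate
16 | (4aR,9bS)-N1,N4-methylene derivative of the target | O=C1CC[C@]23/C=C\C(=O)NCCCCN5CCCN(C5)C(=O)/C=C\c4ccc(c2c4)O[C@@H]3C1 | intermediate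
17 | CNP0415009.2, (4aR,9bS,Z,Z) | O=C1CC[C@]23/C=C\C(=O)NCCCCNCCCNC(=O)/C=C\c4ccc(c2c4)O[C@@H]3C1 | target

**Step count**
Total steps: 9. Longest linear sequence: 7 (for example 3, 4, 5, 6, 7, 8, 9, or 1, 2, 5, 6, 7, 8, 9).

**Three steps most likely to fail**

Step 6, the macrocyclising oxidative coupling.
- The aryl silyl ether is only a moderate nucleophile.
- Ortho attack would give a biaryl, oligomers may form, and acid could trigger a dienone–phenol shift. A modest yield is expected.
- The fallback gives up the ring-closing C–C coupling. It sets out from 9 and 5 and comes back at 12.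
- Compound 9, as its bis(trifluoroacetate), is oxidised with PIFA in HFIP at 0.1 M in the presence of 5 equiv of 5, with the excess recovered. The same para–ortho bond then forms intermolecularly and gives the seco amino acid dienone F1.
- The ring is closed at the N1 amide by high-dilution lactamisation (DIC, HOAt, 1 mM), which gives 12.

Step 7, semi-hydrogenation next to a dienone.
- The dienone C=C bonds may be hydrogenated, and the neopentyl-type ynamide may react slowly.
- The fallback moves the hydrogenation to a stage where no enone is left. It sets out from 12 and comes back at 16.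
- Compound 12 is first desymmetrised by iminium-catalysed asymmetric transfer hydrogenation (chiral primary-amine salt, Hantzsch ester). This activates only the ketone and leaves the ynamides alone, giving the (S)-diyne enone F2.
- TBAF/AcOH triggers the oxa-Michael closure to the cis-fused diyne ketone F3.
- Lindlar reduction of F3 gives 16.

Step 8, CuH desymmetrisation.
- Discrimination between aryl and Z-alkenyl groups at the quaternary carbon may give low ee. Over-reduction or attack on the acrylamides is also possible.
- The fallback sets the stereochemistry by dynamic resolution instead of catalyst control. It sets out from 13 and comes back at 16.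
- TBAF/AcOH on 13 gives, by spontaneous oxa-Michael closure, the racemic cis-fused enone F4.
- The enantiomers of this enone interconvert through the achiral phenol–dienone (retro-oxa-Michael, catalytic Et3N, warm EtOH).
- The enone is therefore driven by crystallisation-induced asymmetric transformation into the (4aR,9bS)-enone di-p-toluoyltartrate salt F5. The enantiomer of the acid is chosen so that the salt of this enone crystallises.
- Free-basing and immediate achiral 1,4-reduction with [(Ph3P)CuH]6 locks the configuration and gives 16.

**Further compounds**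
F1 | step 6 | seco amino acid dienone: 4-alkynyl-4-aryl-cyclohexa-2,5-dienone with free ring NH and free arylpropiolic acid | O=C1C=CC(C=C1)(C#CC(=O)NCCCCN2CCCNC2)c3cc(ccc3O[Si](C(C)C)(C(C)C)C(C)C)C#CC(=O)O
F2 | step 7 | (S)-diyne enone macrocycle | O=C1CC[C@]2(C=C1)C#CC(=O)NCCCCN3CCCN(C3)C(=O)C#Cc4ccc(O[Si](C(C)C)(C(C)C)C(C)C)c2c4
F3 | step 7 | (4aR,9bS)-cis-fused diyne ketone | O=C1CC[C@]23C#CC(=O)NCCCCN5CCCN(C5)C(=O)C#Cc4ccc(c2c4)O[C@@H]3C1
F4 | step 8 | rac-(4aR*,9bS*)-cis-fused enone (one enantiomer drawn) | O=C1C=C[C@]23/C=C\C(=O)NCCCCN5CCCN(C5)C(=O)/C=C\c4ccc(c2c4)O[C@@H]3C1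
F5 | step 8 | (4aR,9bS)-enone di-p-toluoyltartrate salt (the structure does not show the hand of the acid) | O=C1C=C[C@]23/C=C\C(=O)NCCCCN5CCCN(C5)C(=O)/C=C\c4ccc(c2c4)O[C@@H]3C1.Cc1ccc(cc1)C(=O)OC(C(C(=O)O)OC(=O)c1ccc(C)cc1)C(=O)O
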